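**Strategy.** Ring A carries the ether oxygen O1 (on C8a) and the benzylic carbon C4 (on C4a) on neighbouring carbons, so cutting O1–C2 and C3–C4 turns ring C into the [4+2] adduct of an ortho-quinone methide (O1–C8a–C4a–C4) and the vinyl group of ring B. In one operation the key step joins both halves, closes ring C, sets C2 under the control of a chiral phosphoric acid and leaves a methoxy group on C4 as a latent ketone. Its precursors are a geranylated salicylaldehyde whose only free hydroxyl is the future O1, which fixes the 6-geranyl pattern, and a 3,5-bis(silyloxy)styrene.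

Key step: step 8

Abbreviations: geranyl = (2E)-3,7-dimethylocta-2,6-dien-1-yl; MOM = methoxymethyl; TIPS = triisopropylsilyl; TBS = tert-butyldimethylsilyl.

Remark (catalyst): the sense of induction of the binaphthyl phosphoric acid cannot be assigned in advance for this substrate pair; the acid enantiomer that gives the 2S series is chosen after a first run.

Remark (design): the third oxygen of ring A is masked as a TIPS ether, so that the two MOM ethers direct geranylation between them and the freed phenol then directs formylation to its own ortho carbon. Ring B carries TBS ethers, because bulky, weakly basic silyloxy groups shield the resorcinol-type ring carbons from Friedel–Crafts capture, do not compete for the phosphoric acid, and still fall in the final acidic methanolysis.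

**Step 1**
Reactants: 1 phloroglucinol
Product: 2 5-(triisopropylsilyloxy)benzene-1,3-diol
Conditions: 1 (3 equiv), TIPSCl (1 equiv), imidazole, DMF, 0 °C to rt
Reagents that add atoms: triisopropylsilyl chloride, CC(C)[Si](Cl)(C(C)C)C(C)C
Why: Statistical monosilylation of a threefold-symmetric triol, in which the cheap triol in excess should consume the bulky silyl chloride in the first silylation and the unreacted, water-soluble triol is washed out.

**Step 2**
Reactants: 2 5-(triisopropylsilyloxy)benzene-1,3-diol
Product: 3 1,3-bis(methoxymethoxy)-5-(triisopropylsilyloxy)benzene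
Conditions: MOMCl, i-Pr2NEt, CH2Cl2, 0 °C to rt
Reagents that add atoms: chloromethyl methyl ether, COCCl
Why: O-Alkylation of the two remaining phenols with MOMCl under an amine base, which leaves the aryl TIPS ether untouched.

**Step 3**
Reactants: 3 1,3-bis(methoxymethoxy)-5-(triisopropylsilyloxy)benzene; 4 geranyl bromide
Product: 6 2-geranyl-1,3-bis(methoxymethoxy)-5-(triisopropylsilyloxy)benzene, via aryllithium 5 (not isolated)
Conditions: n-BuLi, THF, 0 °C; then 4, −78 °C to rt
Reagents that add atoms: none
Why: Directed ortho-metalation, in which the two MOM ethers jointly guide n-BuLi to the carbon between them while the bulky, poorly coordinating TIPS ether blocks the other ring carbons, followed by SN2 displacement of the primary allylic bromide with retention of the E alkene.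

**Step 4**
Reactants: 6 2-geranyl-1,3-bis(methoxymethoxy)-5-(triisopropylsilyloxy)benzene
Product: 7 4-geranyl-3,5-bis(methoxymethoxy)phenol
Conditions: tetrabutylammonium fluoride, AcOH, THF, 0 °C
Reagents that add atoms: none
Why: Fluoride-induced cleavage of an aryl silyl ether, buffered with acetic acid so that the electron-rich phenol is never present as a free phenoxide, with MOM ethers and alkenes inert.

**Step 5**
Reactants: 7 4-geranyl-3,5-bis(methoxymethoxy)phenol
Product: 9 3-geranyl-6-hydroxy-2,4-bis(methoxymethoxy)benzaldehyde, via hydroxymethyl phenol 8 (not isolated)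
Conditions: MgCl2, Et3N, paraformaldehyde, THF, reflux
Reagents that add atoms: paraformaldehyde (as formaldehyde), C=O
Why: Casnati–Skattebøl ortho-formylation, in which the magnesium phenoxide delivers formaldehyde only to a carbon ortho to the free oxygen (the two are equivalent) and a second formaldehyde oxidises the benzylic alkoxide of 8 by hydride transfer, so the only free hydroxyl ends next to the formyl group and away from the geranyl chain.

**Step 6**
Reactants: 10 3,5-dihydroxybenzaldehyde
Product: 11 3,5-bis(tert-butyldimethylsilyloxy)benzaldehyde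
Conditions: TBSCl, imidazole, DMF, rt
Reagents that add atoms: tert-butyldimethylsilyl chloride, CC(C)(C)[Si](C)(C)Cl
Why: Standard imidazole-mediated silylation of both phenols.

**Step 7**
Reactants: 11 3,5-bis(tert-butyldimethylsilyloxy)benzaldehyde
Product: 12 1,3-bis(tert-butyldimethylsilyloxy)-5-vinylbenzene
Conditions: Ph3PCH3Br, KOt-Bu (slightly less than the salt), THF, 0 °C to rt
Reagents that add atoms: methyltriphenylphosphonium bromide, C[P+](c1ccccc1)(c1ccccc1)c1ccccc1.[Br-]
Why: Wittig methylenation of an aromatic aldehyde, with the base kept below the phosphonium salt so that no free alkoxide attacks the aryl silyl ethers.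

**Step 8**
Reactants: 9 3-geranyl-6-hydroxy-2,4-bis(methoxymethoxy)benzaldehyde; 12 1,3-bis(tert-butyldimethylsilyloxy)-5-vinylbenzene; 13 trimethyl orthoformate
Product: 16 (2S,4S)-2-[3,5-bis(tert-butyldimethylsilyloxy)phenyl]-6-geranyl-4-methoxy-5,7-bis(methoxymethoxy)chromane, via dimethyl acetal 14 (not isolated), via ortho-quinone methide 15 (not isolated)
Conditions: 3,3′-bis(2,4,6-triisopropylphenyl)-1,1′-binaphthyl-2,2′-diyl hydrogen phosphate (10 mol%, using the enantiomer that gives 16), 13 (3 equiv), 12 (3 equiv), 5 Å MS, toluene, 0 °C to rt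
Reagents that add atoms: trimethyl orthoformate (13), COC(OC)OC
Why: Proposed new method: the phosphoric acid converts 9 and 13 into dimethyl acetal 14 and ionises it to an ortho-hydroxybenzyl oxocarbenium ion, the O-protonated form of quinone methide 15, which stays bound to the chiral phosphate by ion pairing and a hydrogen bond from the phenolic O–H; the styrene CH2 then bonds to C4 while the phenol oxygen closes on the developing benzylic cation at C2, an asynchronous inverse-demand hetero-Diels–Alder reaction. The closest known chemistry is the racemic acid-catalysed three-component assembly of 2,4-cis-4-alkoxyflavans from salicylaldehydes, orthoformates and styrenes, together with chiral phosphoric acid [4+2] cycloadditions of ortho-quinone methides with alkenes that carry a hydrogen-bond donor; the enantioselective use of a plain styrene is the untested part. Ring C closes as a six-membered ring by intermolecular [4+2] cycloaddition, C3–C4 forming ahead of O1–C2. C2 is set by the catalyst, whose 2,4,6-triisopropylphenyl walls should leave one face of the bound heterodiene open to the alkene, and C4 follows from endo placement of the aryl group (2,4-cis), which is of no consequence because step 9 removes that centre. The step needs Markovnikov regiochemistry, secured by the benzylic character of C2, a single phenol partner, secured by the MOM ether on the other ortho oxygen so that the geranyl group must end on C6, and preference for the vinyl group over the geranyl alkenes and the arene carbons, secured by excess styrene, by the hindered trisubstituted alkenes, by the TBS shielding of ring B and by an acid too weak to protonate an alkene.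

**Step 9**
Reactants: 16 (2S,4S)-2-[3,5-bis(tert-butyldimethylsilyloxy)phenyl]-6-geranyl-4-methoxy-5,7-bis(methoxymethoxy)chromane
Product: 18 (2S)-2-[3,5-bis(tert-butyldimethylsilyloxy)phenyl]-6-geranyl-5,7-bis(methoxymethoxy)chroman-4-one, via methyl hemiketal 17 (not isolated)
Conditions: 2,3-dichloro-5,6-dicyano-1,4-benzoquinone (DDQ, 1.2 equiv), CH2Cl2/pH 7 phosphate buffer (10:1), 0 °C
Reagents that add atoms: water, O
Why: DDQ oxidation of an electron-rich benzylic ether, in which hydride leaves C4 (activated by its methoxy group and by the ortho and para oxygens of ring A), water adds and hemiketal 17 loses methanol, while the geranyl CH2 should be spared because its cation would have to lie coplanar with a ring carbon flanked by two MOM ethers, and C2 is not involved.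

**Step 10**
Reactants: 18 (2S)-2-[3,5-bis(tert-butyldimethylsilyloxy)phenyl]-6-geranyl-5,7-bis(methoxymethoxy)chroman-4-one
Product: 19 Schizolaenone C, (2S)-2-(3,5-dihydroxyphenyl)-6-geranyl-5,7-dihydroxychroman-4-one
Conditions: HCl (1.25 M in MeOH), rt to 40 °C, stopped at full conversion
Reagents that add atoms: none
Why: Acid-catalysed methanolysis should cleave the two aryl MOM acetals and the two aryl TBS ethers in one operation, and since no base is present the retro-oxa-Michael ring opening that would racemise C2 is avoided, while the mild temperature should spare the geranyl alkenes.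

**Compound list**

1 | phloroglucinol | Oc1cc(O)cc(O)c1 | starting material
2 | 5-(triisopropylsilyloxy)benzene-1,3-diol | CC(C)[Si](Oc1cc(O)cc(O)c1)(C(C)C)C(C)C | intermediate
3 | 1,3-bis(methoxymethoxy)-5-(triisopropylsilyloxy)benzene | COCOc1cc(OCOC)cc(O[Si](C(C)C)(C(C)C)C(C)C)c1 | intermediate
4 | geranyl bromide, (2E)-1-bromo-3,7-dimethylocta-2,6-diene | CC(C)=CCC/C(C)=C/CBr | starting material
5 | 2,6-bis(methoxymethoxy)-4-(triisopropylsilyloxy)phenyllithium | [Li]c1c(OCOC)cc(O[Si](C(C)C)(C(C)C)C(C)C)cc1OCOC | intermediate (not isolated)
6 | 2-geranyl-1,3-bis(methoxymethoxy)-5-(triisopropylsilyloxy)benzene | CC(C)=CCC/C(C)=C/Cc1c(OCOC)cc(O[Si](C(C)C)(C(C)C)C(C)C)cc1OCOC | intermediate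
7 | 4-geranyl-3,5-bis(methoxymethoxy)phenol | CC(C)=CCC/C(C)=C/Cc1c(OCOC)cc(O)cc1OCOC | intermediate
8 | 4-geranyl-2-(hydroxymethyl)-3,5-bis(methoxymethoxy)phenol, present as its magnesium salt | CC(C)=CCC/C(C)=C/Cc1c(OCOC)cc(O)c(CO)c1OCOC | intermediate (not isolated)
9 | 3-geranyl-6-hydroxy-2,4-bis(methoxymethoxy)benzaldehyde | CC(C)=CCC/C(C)=C/Cc1c(OCOC)cc(O)c(C=O)c1OCOC | intermediate
10 | 3,5-dihydroxybenzaldehyde | O=Cc1cc(O)cc(O)c1 | starting material
11 | 3,5-bis(tert-butyldimethylsilyloxy)benzaldehyde | CC(C)(C)[Si](C)(C)Oc1cc(C=O)cc(O[Si](C)(C)C(C)(C)C)c1 | intermediate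
12 | 1,3-bis(tert-butyldimethylsilyloxy)-5-vinylbenzene | C=Cc1cc(O[Si](C)(C)C(C)(C)C)cc(O[Si](C)(C)C(C)(C)C)c1 | intermediate
13 | trimethyl orthoformate | COC(OC)OC | starting material
14 | 2-(dimethoxymethyl)-4-geranyl-3,5-bis(methoxymethoxy)phenol | CC(C)=CCC/C(C)=C/Cc1c(OCOC)cc(O)c(C(OC)OC)c1OCOC | intermediate (not isolated)
15 | (E)-4-geranyl-6-(methoxymethylidene)-3,5-bis(methoxymethoxy)cyclohexa-2,4-dien-1-one, shown as the E isomer; it reacts as its O-protonated oxocarbenium phosphate ion pair | CC(C)=CCC/C(C)=C/CC1=C(OCOC)/C(=C\OC)C(=O)C=C1OCOC | intermediate (not isolated)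
16 | (2S,4S)-2-[3,5-bis(tert-butyldimethylsilyloxy)phenyl]-6-geranyl-4-methoxy-5,7-bis(methoxymethoxy)chromane (2,4-cis) | CC(C)=CCC/C(C)=C/Cc1c(OCOC)cc2c(c1OCOC)[C@@H](OC)C[C@@H](c1cc(O[Si](C)(C)C(C)(C)C)cc(O[Si](C)(C)C(C)(C)C)c1)O2 | intermediate
17 | (2S)-2-[3,5-bis(tert-butyldimethylsilyloxy)phenyl]-6-geranyl-4-methoxy-5,7-bis(methoxymethoxy)chroman-4-ol (C4 epimers) | CC(C)=CCC/C(C)=C/Cc1c(OCOC)cc2c(c1OCOC)C(O)(OC)C[C@@H](c1cc(O[Si](C)(C)C(C)(C)C)cc(O[Si](C)(C)C(C)(C)C)c1)O2 | intermediate (not isolated)
18 | (2S)-2-[3,5-bis(tert-butyldimethylsilyloxy)phenyl]-6-geranyl-5,7-bis(methoxymethoxy)chroman-4-one | CC(C)=CCC/C(C)=C/Cc1c(OCOC)cc2c(c1OCOC)C(=O)C[C@@H](c1cc(O[Si](C)(C)C(C)(C)C)cc(O[Si](C)(C)C(C)(C)C)c1)O2 | intermediate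
19 | Schizolaenone C, (2S)-2-(3,5-dihydroxyphenyl)-6-geranyl-5,7-dihydroxychroman-4-one | CC(C)=CCC/C(C)=C/Cc1c(O)cc2c(c1O)C(=O)C[C@@H](c1cc(O)cc(O)c1)O2 | target

**Step count.** Total: 10 steps. Longest linear sequence: 8 steps (steps 1–5, 8, 9, 10); steps 6 and 7 form the short branch to the styrene.

**Steps most likely to fail**

1. Step 8. The ion pair may discriminate the two faces poorly, since the styrene offers no hydrogen-bond handle. The benzylic cation may also be diverted into Friedel–Crafts attack on electron-rich arene carbons or into capture by a geranyl alkene. Fallback (known chemistry, stereocontrol moved to a resolution): setting out from 9, 12 and 13, the union is run with an achiral acid (diphenyl phosphate or catalytic TsOH·H2O, CH2Cl2, −20 °C to rt, 12 in excess), which should give racemic 2,4-cis-4-methoxyflavan F1. Oxidation as in step 9 should then give racemic flavanone F2. Kinetic resolution by asymmetric transfer hydrogenation (RuCl(p-cymene)[(R,R)-N-tosyl-1,2-diphenylethylenediamine], HCO2H/Et3N, rt, stopped near half conversion) is expected to reduce the 2R ketone to (2R,4R)-cis-flavan-4-ol F3 and to leave the 2S ketone. That ketone is compound 18, where the route is rejoined; at most half of the material is carried on, and the catalyst antipode is exchanged if the opposite ketone is consumed.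

2. Step 9. Hydride abstraction may occur at the benzylic–allylic CH2 of the geranyl chain instead of C4, it may be slow if the C4–H bond lies near the arene plane, or the enol ether may be oxidised further towards the flavone. Fallback: setting out from 16, the benzylic methyl ether is solvolysed (pyridinium p-toluenesulfonate, acetone/H2O, 40 °C), an SN1 exchange through the stabilised C4 cation that is favoured by exactly the conformation that disfavours hydride loss. This should give flavan-4-ol F4 as a mixture of C4 epimers, which is oxidised with Dess–Martin periodinane (NaHCO3, CH2Cl2, rt) to compound 18.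

3. Step 3. Metalation may take place at a ring carbon next to the silyl ether, with silyl migration, or the aryllithium may attack the allylic bromide in the SN2′ sense and give the branched isomer. Fallback: setting out from 1 (in excess), direct Friedel–Crafts C-geranylation (geraniol, BF3·OEt2, dioxane, rt) gives 2-geranylphloroglucinol F5. TIPSCl and imidazole should silylate the unhindered hydroxyl para to the chain to give 2-geranyl-5-(triisopropylsilyloxy)benzene-1,3-diol F6. MOMCl and i-Pr2NEt then cap the two hydroxyls flanking the chain and return to compound 6.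

**Further compounds**

F1 | step 8 | racemic 2,4-cis-2-[3,5-bis(tert-butyldimethylsilyloxy)phenyl]-6-geranyl-4-methoxy-5,7-bis(methoxymethoxy)chromane | CC(C)=CCC/C(C)=C/Cc1c(OCOC)cc2c(c1OCOC)C(OC)CC(c1cc(O[Si](C)(C)C(C)(C)C)cc(O[Si](C)(C)C(C)(C)C)c1)O2
F2 | step 8 | racemic 2-[3,5-bis(tert-butyldimethylsilyloxy)phenyl]-6-geranyl-5,7-bis(methoxymethoxy)chroman-4-one | CC(C)=CCC/C(C)=C/Cc1c(OCOC)cc2c(c1OCOC)C(=O)CC(c1cc(O[Si](C)(C)C(C)(C)C)cc(O[Si](C)(C)C(C)(C)C)c1)O2
F3 | step 8 | (2R,4R)-2-[3,5-bis(tert-butyldimethylsilyloxy)phenyl]-6-geranyl-5,7-bis(methoxymethoxy)chroman-4-ol (2,4-cis) | CC(C)=CCC/C(C)=C/Cc1c(OCOC)cc2c(c1OCOC)[C@H](O)C[C@H](c1cc(O[Si](C)(C)C(C)(C)C)cc(O[Si](C)(C)C(C)(C)C)c1)O2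
F4 | step 9 | (2S)-2-[3,5-bis(tert-butyldimethylsilyloxy)phenyl]-6-geranyl-5,7-bis(methoxymethoxy)chroman-4-ol (C4 epimers) | CC(C)=CCC/C(C)=C/Cc1c(OCOC)cc2c(c1OCOC)C(O)C[C@@H](c1cc(O[Si](C)(C)C(C)(C)C)cc(O[Si](C)(C)C(C)(C)C)c1)O2
F5 | step 3 | 2-geranylbenzene-1,3,5-triol | CC(C)=CCC/C(C)=C/Cc1c(O)cc(O)cc1O
F6 | step 3 | 2-geranyl-5-(triisopropylsilyloxy)benzene-1,3-diol | CC(C)=CCC/C(C)=C/Cc1c(O)cc(O[Si](C(C)C)(C(C)C)C(C)C)cc1O
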